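In a one-step world substrate becomes target and stops there, so one product peak grows and nobody asks who leads. These flasks show a second peak beside it.

| flask | substrate | gas phase | temperature | remark | time |
|---|---|---|---|---|---|
| oak | 27 mM | 1.9 mM (held) | 10 °C | run made earlier |  |
| alder | 42 mM | 1.9 mM (held) | 29 °C | run made earlier |  |
| red | 19 mM | 1.9 mM (held) | 25 °C |  | 12 h |
| grey | 19 mM | 1.9 mM (held) | 33 °C |  | 12 h |

| run | time / h | side product / % | isomer of the product / % | target / % | substrate / % |
|---|---|---|---|---|---|
| oak | 1.00 | 0.3 | 0 | 3.1 | 96.5 |
| oak | 3.00 | 0.8 | 0 | 11.8 | 86.9 |
| oak | 6.00 | 3.3 | 0 | 22.9 | 72.2 |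
| oak | 15.0 | 12.3 | 3.6 | 46.9 | 37.8 |
| alder | 0.500 | 0 | 0 | 1.9 | 97.5 |
| alder | 1.33 | 0.7 | 0.5 | 4.9 | 93.0 |
| alder | 3.00 | 5.6 | 1.4 | 11.0 | 81.7 |
| alder | 8.00 | 23.4 | 7.7 | 22.9 | 47.1 |

(readings scatter by 0.5 percentage points)

- a species is counted by the substrate in it: one side product counts as two
- at the start none of the gas phase is in solution

- which of these there is most of at the end, counted by the substrate in it, red (substrate / side product / isomer of the product / target)
- which of these there is most of at the end, counted by the substrate in it, grey (substrate / side product / isomer of the product / target)
- final amount of the leader among these, as a percentage of the substrate charged, in red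
- final amount of the leader among these, as a percentage of the substrate charged, in grey

**Which peak comes first, target or isomer?**
Target. In oak and alder it is read before any isomer, so I treat this as a consecutive (series) reaction: target goes on to isomer with a first-order constant k.

**What do you watch?**
The tilt τ, isomer over target. The even split, τ = 1, is the zero of my scale, and above it the isomer leads.

**How do you get k from so few readings?**
Suppose target P rises about straight from zero. Its mean is then half its last reading, so the isomer E read at time t gives k ≈ 2E/(Pt). Oak gives 0.0102 /h and alder 0.0841 /h, a factor of 8.21.

**And at the new temperatures?**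
I take ln k as straight in temperature. That gives 0.0540 /h for red and 0.131 /h for grey. With τ ≈ kt/2 at 12 h, my end tilt is 0.324 in red and 0.786 in grey. Both stand below the tie, so I name target in both flasks.

**Alder's target bends over. Isn't "straight from zero" your weak spot?**
It is. A bowed curve has a mean above that straight-line value, so k reads high. But τ ≈ kt/2 reuses the same straight line, and at a given k that reads low for a bowed target, so the two slips pull opposite ways. Grey's tilt would need to be 1.27 times larger to reach the tie, and I put no sign on what the two slips leave, so target in grey is my call with that margin and no more.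

The forecast gives target at 48 % in red and isomer of the product at 39 % in grey, calling grey “nearly a tie, with a slight lean to isomer”. On grey's leader my reckoning differs from it.

The flasks end with target at 53.1 % in red and target at 42.2 % in grey.

    substrate + target → side product (k = 0.0499 /M/min, Ea = 51.0 kJ/mol)
    dissolved gas → decomposed reagent (k = 2.64 × 10⁻⁴ /min, Ea = 104 kJ/mol)
    gas phase ⇌ dissolved gas, rate k3*(csat - [dissolved gas]) (kL = 0.0230 /min)
    target ⇌ isomer of the product (K = 1.61, k = 8.97 × 10⁻⁴ /min, Ea = 88.0 kJ/mol, ΔH = −12.0 kJ/mol)
    substrate + dissolved gas → target (k = 3.27 /M/min, Ea = 60.0 kJ/mol)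
    (constants at 25 °C)

Grey's end peaks give a tilt of 0.822 against the reckoned 0.786, and red's give 0.369 against 0.324. The main reason for what grey's target lacks is isomerisation: without that step, both ways, it ends at 72.3 % instead of 42.2 %. Take the same flask as red, run at 40 °C: the tilt reckons to 1.71, past the tie, and there the isomer of the product leads, 40.5 % against 35.4 % of target.

The readings were computed with made-up constants; noise was put on by code.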